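The data stem from a simulated flask with made-up constants; scatter was added.

The spring run ends with 49.9% of its starting material left over, and that leftover has stood still since 1.04 d. So the second substrate, charged at 0.500 equiv, is the limiting reagent, and our books hold 50.0% of the starting material charged. We ask where that goes in each flask.

the same everywhere: starting material 0.12 M

|  | second substrate | free enzyme | temperature | remark | time |
|---|---|---|---|---|---|
| dawn | 0.50 equiv | 0.004 mol% | −29 °C | run made earlier |  |
| spring | 0.50 equiv | 0.016 mol% | −4 °C | run made earlier |  |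
| alder | 0.500 equiv | 0.008 mol% | 5 °C |  | 3.0 d |
| larch | 0.500 equiv | 0.008 mol% | −40 °C |  | 3.0 d |
| maple | 0.500 equiv | 0.008 mol% | −10 °C |  | 3.0 d |
| cedar | 0.500 equiv | 0.008 mol% | −25 °C |  | 3.0 d |

| run | time / d | target / % | starting material / % |
|---|---|---|---|
| dawn | 1.04 | 1.0 | 99.3 |
| dawn | 2.50 | 1.8 | 98.2 |
| dawn | 6.00 | 5.4 | 94.6 |
| dawn | 10.0 | 8.1 | 91.3 |
| dawn | 15.0 | 12.6 | 87.4 |
| dawn | 20.0 | 17.2 | 82.9 |
| spring | 0.417 | 26.8 | 72.4 |
| spring | 0.625 | 38.6 | 61.2 |
| spring | 1.04 | 48.1 | 49.6 |
| spring | 1.67 | 45.2 | 49.8 |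
| spring | 2.50 | 42.2 | 50.0 |
| spring | 4.00 | 38.1 | 49.9 |
| spring | 6.00 | 33.0 | 49.9 |

(standard deviation of a reading: 0.3 percentage points)

1. the flask with the highest amount of target, in percent of the starting material charged ("all alike" if they lie within 1.5 percentage points) (alder / larch / maple / cedar / all alike)
2. final target, as a percentage of the starting material charged, in alder
3. final target, as a percentage of the starting material charged, in larch
4. final target, as a percentage of the starting material charged, in maple
5. final target, as a percentage of the starting material charged, in cedar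



The first entry is what gets spent. As a fraction of the charge, target grows at 0.643 d⁻¹ up to the first reading of the spring run and at 0.00860 d⁻¹ over the whole dawn run. We assume speed goes with the enzyme, which these two runs can't test. Per unit of enzyme, then, the gap of 25.0 K multiplies speed by 18.7. The warming that doubles it is 5.92 K, the doubling step.

The second entry is what is lost. In the spring run target falls from 48.1% to 33.0% while starting material stays flat, a loss of 0.0760 d⁻¹. We borrow the same step for it, which is a guess.

Our books, counted from the spring run: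

Maple: speed 0.159 d⁻¹, spent 47.7%, lost on the average target at 0.0376 d⁻¹, target 45.1%.

Alder: speed 0.922 d⁻¹, limit reached at 0.542 d, then loss at 0.218 d⁻¹, target 29.3%.

Cedar stands at −25 °C and larch at −40 °C, so by this rule each spends less than maple. We expect maple to hold the most.

The forecast names maple, with alder 27%, larch 1.2%, maple 44% and cedar 8.7%. Its words: “Alder finishes within 0.6 d, then loses roughly half, leaving about 27%.” Our alder stands higher than its figure.

The flasks give alder 30.3%, larch 1.08%, maple 45.4% and cedar 8.61%, so the most is in maple.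

    second complex → free enzyme + target (k = 192 min⁻¹, Ea = 73.0 kJ mol⁻¹)
    second substrate + loaded enzyme ⇌ second complex (K = 17.0 L mol⁻¹, k = 8670 L mol⁻¹ min⁻¹, Ea = 47.0 kJ mol⁻¹, ΔH = −24.0 kJ mol⁻¹)
    first complex ⇌ loaded enzyme + first product (K = 0.0759 M, k = 9.25 min⁻¹, Ea = 67.0 kJ mol⁻¹, ΔH = −56.0 kJ mol⁻¹)
    starting material + free enzyme ⇌ first complex (K = 60.8 L mol⁻¹, k = 2950 L mol⁻¹ min⁻¹, Ea = 39.0 kJ mol⁻¹, ΔH = −40.0 kJ mol⁻¹)
    free enzyme → unfolded enzyme (k = 1.68 × 10⁻⁶ min⁻¹, Ea = 193 kJ mol⁻¹)
    target + first product → side product (k = 0.00298 L mol⁻¹ min⁻¹, Ea = 72.0 kJ mol⁻¹)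
    (constants at 5 °C)

Maple holds 45.4% of target. At 3.00 d its loss entry stands as 2.06% of side product. Now carry the doubling step to cedar, counting from the dawn run: speed 0.0275 d⁻¹, so 8.25% spent by 3.0 d. Cedar holds 8.61%.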